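## Analysis of the target

The target is a (2R)-2-(prop-1-en-2-yl)-2,3-dihydrobenzofuran whose benzene ring (C3a, C4, C5, C6, C7, C7a) carries no hydrogen. It bears O1 on C7a, free hydroxyls on C4 and C6, a 2-methylpropanoyl group on C5, the ring methylene C3 on C3a, and on C7 a methylene bridge to C3′ of a 6-ethyl-4-hydroxy-5-methyl-2H-pyran-2-one. C2 is the only stereocentre; nothing in the molecule can relay chirality to it, so it must be set by a reagent, and the SMILES fixes it as R. The C2–O1 bond is an allylic aryl ether bond that protic and Lewis acids ionise or open, and the isopropenyl group is sensitive to acid and to electrophilic halogen. The acylphloroglucinol is easily oxidised, and the methylene bridge between two enolic rings can revert to a quinone methide by retro-Michael cleavage. The difficulty is twofold: three oxygens with different fates (one ring ether, two free hydroxyls) must be placed between three different carbon groups without regiochemical ambiguity, and the last steps must avoid acid. The strategy rests on the strict alternation C7a(O)–C7(C)–C6(O)–C5(C)–C4(O)–C3a(C): a 3-alkoxycyclobutenone supplies C7a, C3a, C4 and C5, and a siloxyalkyne supplies C7 and C6. The three oxygens then come from three different atoms (ketene oxygen, silyl ynol ether oxygen, vinylogous ester oxygen) and arrive already told apart.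

## Retrosynthetic reasoning

**Bridge, C7–CH2 to C3′.** 35 is cut between the bridging methylene and C3′ of the pyranone, giving the o-quinone methide 34 and pyranone 32. 34 comes from diphenol 33 by loss of the methoxy group, and 33 from ketone 27 by fluoride-induced removal of both silicon-based groups. This bond is the most fragile one in the target, so it is made last. The forward reaction must free O6 and O4, expel methoxide from the C7 benzylic carbon, and alkylate 32 at carbon.

**Pyranone.** 32 is opened at the lactone bond O1′–C2′ to the diketo ester 31. 31 is cut between its C4 and C5 to dianion 30 of β-keto ester 28 and amide 29. This is a two-step, protecting-group-free preparation of the small half.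

**Acyl group on C5.** 27 is taken back to carbinol 26, and 26 is cut at the C5–carbon bond to aryllithium 25 and aldehyde 24. 25 comes from bromide 23 by halogen–metal exchange. The usual electrophilic acylation is avoided because its Lewis acid would ionise the trioxygenated benzylic ether at C7 and the allylic C2–O1 bond; the polarity is therefore inverted. C5 is the only ring position with a hydrogen, so no regiochemical question arises.

**Isopropenyl group and bromine.** 23 is derived from tertiary alcohol 22 by syn-dehydration, and 22 from 21 by electrophilic bromination. Bromine is introduced while the molecule has no alkene.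

**Dihydrofuran, O1–C2.** 21 is cut at O1–C2 to epoxy phenol 20. The forward step is a 5-exo opening with inversion, so the epoxide carbon must be S to give (R)-C2. 20 is released from acetate 19, 19 comes from alkene 18 by an enantioselective dioxirane epoxidation of the Shi type, and 18 from phenol 17 by acetylation. The acetate is needed because the free, electron-rich phenol would not survive the oxidant; its removal then triggers the ring closure.

**Benzene ring (strategic disconnection).** 17 is cut at C7a–C7 and C6–C5 (and formally at C7a–C3a, which is broken and re-formed) to cyclobutenone 9 and siloxyalkyne 13. One operation builds the ring and delivers O7a free, O6 silylated, O4 alkylated and C5 as the only ring C–H. The forward reaction must control only the orientation of the alkyne on the ketene.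

**Cyclobutenone.** 9 is cut across the four-membered ring to ketene 8 and ynol ether 5; 8 comes from acid chloride 7 and this from acid 6. 5 comes from dichlorovinyl ether 3, made from alcohol 1 and 2. The oxygen destined for C4 is carried as a 2-(trimethylsilyl)ethyl ether. A plain alkyl ether there could be removed only with a boron halide or a thiolate, which the benzylic ether, the ortho-acyl silyl ether and the allylic aryl ether would not tolerate.

**Siloxyalkyne.** 13 is cut at O–Si to ynolate 12, and 12 at C–O to acetylide 11 of alkyne 10. The methoxymethyl group on the alkyne becomes the latent quinone methide carbon at C7 and blocks that ring position.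

## Alternatives that were turned down

**Alternative 1: pyranone built last on a lactone-tethered malonyl unit.**
- Disconnection: the pyranone is cut at C4′–C5′ and O1′–C2′. The bridging CH2 and C2′–C4′ stay on the arene as a malonyl unit whose C2′ carbonyl is tied to O6 in a six-membered aryl lactone (acid chloride A2). The partner is silyl enol ether A3, and the product is A1, the O4-silyl ether of 35.
- Forward key step: A3 is C-acylated by A2, and the new enol oxygen transacylates onto the aryl lactone carbonyl, closing the pyranone and releasing O6.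
- For: the bridge is never made by joining two crowded halves. The lactone tells O6 from O4 and is consumed productively. Only a desilylation follows A1.
- Against: A2 is a malonyl half-chloride with a doubly activated α-hydrogen and should lose HCl to an acylketene or self-condense. A3 can be acylated on oxygen. The second stage needs a weakly nucleophilic enol to attack a crowded aryl ester. Nothing in this plan says how the hexasubstituted, stereodefined arene of A2 is obtained, and making an acid chloride next to an isopropenyl allylic ether is itself delicate.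
- Comparison: on the end-game it is at least as strong as the chosen route. The chosen route offers what it lacks: a one-step construction of the arene with the three oxygens already distinguished.

**Alternative 2: palladium-mediated annulation of an aryl iodide with an enantiopure epoxide.**
- Disconnection: the dihydrofuran is cut at C3–C3a and O1–C7a to aryl iodide A5 and epoxide A6; the product is A4.
- Forward key step: under palladium catalysis with a strained bicyclic alkene as transient mediator (Catellani conditions), the ortho C–H at C3a is alkylated by the CH2 end of A6. The liberated alkoxide then forms the C7a–O1 bond at the former C–I carbon.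
- For: it is convergent. C2 comes unchanged from A6, so no enantioselective oxidation of an electron-rich arene and no inversion argument is needed. In A4, C5–H lies between two acetal ethers and is ideal for directed lithiation, which is better than the bromination and exchange used here.
- Against: the C–H to be alkylated in A5 is flanked by the iodide carbon and an ether-bearing carbon, and A6 carries a fully substituted carbon next to its reacting oxygen, so both bond formations are sterically pressed. The two acetal groups must later be removed with acid in the presence of the allylic aryl ether. The C7 silyl ether and the tertiary silyl ether still need converting into the bridge and the alkene.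
- Comparison: it is as strong or stronger on stereocontrol and on C5 functionalisation, and probably similar in length. The chosen route offers an end-game in which fluoride is the only deprotecting agent, and a substitution pattern fixed by a pericyclic cascade and not by C–H site selectivity at a crowded position.

**Alternative 3: closure of the benzene ring by Claisen condensation.**
- Disconnection: the benzene ring is cut at C4–C5, leading from A7 back to dihydrofuran ester A8.
- Forward key step: with an alkoxide base the central carbon of the 1,3-diketone of A8 attacks the ring ester, alkoxide is lost, and enolisation aromatises the ring.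
- For: it is biomimetic. The acyl group and both hydroxyls arrive unprotected and correctly placed, and C2 is in place before the arene. A7 has C7–H as its only free position, and such acylphloroglucinols are good carbon nucleophiles toward a methylene electrophile derived from 32, so the bridge could be made without protecting groups; this end-game is shorter than the chosen one.
- Against: the ester of A8 is conjugated with the ring oxygen and is a poor electrophile. The diketone chain has competing aldol and O-acylation modes. Alkoxide can deprotonate the ring CH2 of A8 and open the dihydrofuran by β-elimination, and re-closure would scramble C2. Enantiopure A8 needs its own multistep asymmetric synthesis.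
- Comparison: it is stronger on protecting-group economy and on the final coupling. The chosen route sets the stereocentre on a configurationally safe aromatic framework and fixes the ring regiochemistry by orbital-controlled steps.

Key step: step 6

Assumption: 5-methylhex-4-enoic acid and the L-configured enantiomer of the fructose-derived epoxidation ketone are taken as purchasable.

Remark: the oxygen destined for C4 is carried as a 2-(trimethylsilyl)ethyl ether and not as an ethyl ether, so that it leaves with fluoride together with the silyl group on O6.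

## Route

Step 1
Reactants: 1 2-(trimethylsilyl)ethanol; 2 trichloroethene
Product: 3 {2-[(E)-1,2-dichloroethenoxy]ethyl}trimethylsilane
Conditions: KH, THF, 0 °C; then 2, −40 → 20 °C
Reagents that add atoms: none
Why: The potassium alkoxide converts trichloroethene into dichloroacetylene by loss of HCl and adds to it in anti fashion, the standard entry to 1,2-dichlorovinyl ethers; the alkoxide is kept cold so that Peterson-type loss of ethene from the β-silyl alkoxide cannot compete.

Step 2
Reactants: 3 {2-[(E)-1,2-dichloroethenoxy]ethyl}trimethylsilane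
Product: 5 [2-(ethynyloxy)ethyl]trimethylsilane, via lithium alkynyl ether 4 (not isolated)
Conditions: n-BuLi (2.2 equiv), Et2O, −78 → −40 °C; then H2O, −78 °C
Reagents that add atoms: none
Why: Deprotonation and loss of LiCl give the chloroalkynyl ether, a second equivalent exchanges chlorine for lithium, and protonation of 4 gives the terminal ynol ether, the usual elimination route from dichlorovinyl ethers; 5 is kept cold and used soon because ynol ethers with β-hydrogens lose ketene on heating.

Step 3
Reactants: 6 5-methylhex-4-enoic acid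
Product: 7 5-methylhex-4-enoyl chloride
Conditions: (COCl)2, HCONMe2 (cat.), CH2Cl2, 0 → 20 °C; concentrate
Reagents that add atoms: oxalyl chloride, O=C(Cl)C(=O)Cl
Why: Standard acid chloride formation through the chloroiminium salt; cold, brief conditions and removal of HCl with the solvent spare the trisubstituted alkene.

Step 4
Reactants: 7 5-methylhex-4-enoyl chloride; 5 [2-(ethynyloxy)ethyl]trimethylsilane
Product: 9 4-(3-methylbut-2-en-1-yl)-3-[2-(trimethylsilyl)ethoxy]cyclobut-2-en-1-one (racemic), via prenylketene 8 (not isolated)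
Conditions: Et3N, 5 (1.5 equiv), Et2O, slow addition of 7, 20 °C
Reagents that add atoms: none
Why: Dehydrochlorination gives ketene 8, which the ynol ether captures in a [2+2] cycloaddition; its unsubstituted, nucleophilic carbon bonds to the ketene carbonyl carbon, so the alkoxy group ends on C3 and the prenyl group on C4. Slow addition keeps ketene dimerisation down, and the one-carbon tether rules out an intramolecular [2+2] with the prenyl alkene.

Step 5
Reactants: 10 3-methoxyprop-1-yne
Product: 13 3-methoxy-1-(triisopropylsilyloxy)prop-1-yne, via lithium acetylide 11 (not isolated), via lithium ynolate 12 (not isolated)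
Conditions: n-BuLi, THF, −78 °C; t-BuOOLi (from t-BuOOH, LiN(SiMe3)2), −78 → 0 °C; i-Pr3SiOTf, −78 → 0 °C
Reagents that add atoms: tert-butyl hydroperoxide, CC(C)(C)OO; triisopropylsilyl trifluoromethanesulfonate, CC(C)[Si](OS(=O)(=O)C(F)(F)F)(C(C)C)C(C)C
Why: The lithium peroxide transfers oxygen to the acetylide carbon of 11 to give ynolate 12, and the bulky silyl triflate silylates 12 on oxygen, not carbon, to give a storable silyl ynol ether; 12 is kept at or below 0 °C so that the propargylic methoxy group is not eliminated.

Step 6
Reactants: 9 4-(3-methylbut-2-en-1-yl)-3-[2-(trimethylsilyl)ethoxy]cyclobut-2-en-1-one; 13 3-methoxy-1-(triisopropylsilyloxy)prop-1-yne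
Product: 17 6-(methoxymethyl)-2-(3-methylbut-2-en-1-yl)-5-(triisopropylsilyloxy)-3-[2-(trimethylsilyl)ethoxy]phenol, via vinylketene 14 (not isolated), via vinylcyclobutenone 15 (not isolated), via dienylketene 16 (not isolated)
Conditions: 13 (1.5 equiv), PhMe, 80 °C then 110 °C, sealed tube, Ar
Reagents that add atoms: none
Why: Heating opens 9 by four-electron electrocyclic cleavage of C1–C4 to vinylketene 14; the prenyl group should turn outward, which keeps its double bond away from the ketene and excludes an intramolecular [2+2]. The siloxyalkyne 13 then adds across the ketene C=C: its carbon bearing CH2OMe, made nucleophilic by the ynol oxygen, bonds to the ketene carbonyl carbon (C7a–C7) and its oxygen-bearing carbon to the ketene α-carbon (C6–C5), giving 15. 15 opens reversibly to dienylketene 16, and the isomer with the vinyl group turned inward is drained by a six-electron disrotatory electrocyclisation between the ketene carbon and the terminal vinyl carbon (C7a–C3a), the only ring closure of the step; tautomerisation of the cyclohexadienone gives the phenol. The closest known reaction type is the thermal Danheiser benzannulation of cyclobutenones with siloxyalkynes to resorcinol monosilyl ethers, and the extra alkoxy group of 9 turns the product into a phloroglucinol. No stereocentre is formed, and that of racemic 9 is lost on aromatisation. The one selectivity needed is the orientation of the [2+2] step, which the polarisation of the ynol ether secures. The ketene oxygen emerges as the single free hydroxyl on C7a next to the prenyl group, O6 is silylated, O4 is alkylated, and C5 is the only ring C–H. An excess of 13 limits dimerisation of 14 and acylation of the product phenol by 14.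

Step 7
Reactants: 17 6-(methoxymethyl)-2-(3-methylbut-2-en-1-yl)-5-(triisopropylsilyloxy)-3-[2-(trimethylsilyl)ethoxy]phenol
Product: 18 6-(methoxymethyl)-2-(3-methylbut-2-en-1-yl)-5-(triisopropylsilyloxy)-3-[2-(trimethylsilyl)ethoxy]phenyl acetate
Conditions: Ac2O, Et3N, 4-(dimethylamino)pyridine (cat.), CH2Cl2, 0 → 20 °C
Reagents that add atoms: acetic anhydride, CC(=O)OC(C)=O
Why: Acylation of the hindered phenol under nucleophilic catalysis; the acetate masks the electron-rich phenol against the oxidant of step 8 and is the trigger for step 9.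

Step 8
Reactants: 18 6-(methoxymethyl)-2-(3-methylbut-2-en-1-yl)-5-(triisopropylsilyloxy)-3-[2-(trimethylsilyl)ethoxy]phenyl acetate
Product: 19 2-{[(2S)-3,3-dimethyloxiran-2-yl]methyl}-6-(methoxymethyl)-5-(triisopropylsilyloxy)-3-[2-(trimethylsilyl)ethoxy]phenyl acetate
Conditions: 1,2:4,5-di-O-isopropylidene-β-L-erythro-2,3-hexodiulo-2,6-pyranose (30 mol%), KHSO5 (as 2KHSO5·KHSO4·K2SO4), K2CO3, Bu4NHSO4, MeCN–CH2(OMe)2, aq. Na2B4O7/Na2EDTA (pH 10.5), 0 °C
Reagents that add atoms: potassium peroxymonosulfate, [K+].[O-]S(=O)(=O)OO
Why: Shi epoxidation: the dioxirane formed from the ketone and KHSO5 transfers oxygen through a spiro transition state. The D-fructose-derived ketone gives the (R)-epoxide of a 2-methylbut-2-enyl group, so its enantiomer is used and should give the (S)-epoxide. The arene has no free hydroxyl, and the cold, buffered medium limits acetate hydrolysis.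

Step 9
Reactants: 19 2-{[(2S)-3,3-dimethyloxiran-2-yl]methyl}-6-(methoxymethyl)-5-(triisopropylsilyloxy)-3-[2-(trimethylsilyl)ethoxy]phenyl acetate
Product: 21 2-[(2R)-7-(methoxymethyl)-6-(triisopropylsilyloxy)-4-[2-(trimethylsilyl)ethoxy]-2,3-dihydro-1-benzofuran-2-yl]propan-2-ol, via epoxy phenol 20 (not isolated)
Conditions: K2CO3 (0.5 equiv), MeOH, 0 → 20 °C
Reagents that add atoms: none
Why: Methanolysis of the aryl acetate frees the phenoxide of 20, which opens the epoxide at its secondary carbon in a 5-exo SN2 reaction with inversion; the (S)-epoxide carbon becomes (R)-C2 and the former epoxide oxygen remains as the tertiary alcohol. Under basic conditions attack at the tertiary carbon (six-membered ring) does not compete, and the aryl triisopropylsilyl ether should tolerate the brief exposure.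

Step 10
Reactants: 21 2-[(2R)-7-(methoxymethyl)-6-(triisopropylsilyloxy)-4-[2-(trimethylsilyl)ethoxy]-2,3-dihydro-1-benzofuran-2-yl]propan-2-ol
Product: 22 2-[(2R)-5-bromo-7-(methoxymethyl)-6-(triisopropylsilyloxy)-4-[2-(trimethylsilyl)ethoxy]-2,3-dihydro-1-benzofuran-2-yl]propan-2-ol
Conditions: N-bromosuccinimide, MeCN, −20 → 0 °C, dark
Reagents that add atoms: N-bromosuccinimide, O=C1CCC(=O)N1Br
Why: Electrophilic aromatic bromination at C5, the only ring C–H, activated by both flanking oxygens; it is done before any alkene is present.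

Step 11
Reactants: 22 2-[(2R)-5-bromo-7-(methoxymethyl)-6-(triisopropylsilyloxy)-4-[2-(trimethylsilyl)ethoxy]-2,3-dihydro-1-benzofuran-2-yl]propan-2-ol
Product: 23 (2R)-5-bromo-7-(methoxymethyl)-2-(prop-1-en-2-yl)-6-(triisopropylsilyloxy)-4-[2-(trimethylsilyl)ethoxy]-2,3-dihydro-1-benzofuran
Conditions: methyl N-(triethylammoniosulfonyl)carbamate (Burgess reagent), PhMe, 50 °C
Reagents that add atoms: none
Why: Burgess dehydration: syn-elimination from the tertiary sulfamate should take one of six unhindered methyl hydrogens in preference to the single hydrogen on C2, which the adjacent ring oxygen deactivates, as in the established dehydrations of 2-(2-hydroxypropan-2-yl)dihydrobenzofurans. The neutral conditions leave C2–O1 and the benzylic ether intact, and C2 is not touched.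

Step 12
Reactants: 23 (2R)-5-bromo-7-(methoxymethyl)-2-(prop-1-en-2-yl)-6-(triisopropylsilyloxy)-4-[2-(trimethylsilyl)ethoxy]-2,3-dihydro-1-benzofuran; 24 2-methylpropanal
Product: 26 1-[(2R)-7-(methoxymethyl)-2-(prop-1-en-2-yl)-6-(triisopropylsilyloxy)-4-[2-(trimethylsilyl)ethoxy]-2,3-dihydro-1-benzofuran-5-yl]-2-methylpropan-1-ol (both carbinol epimers), via aryllithium 25 (not isolated)
Conditions: t-BuLi (2.1 equiv), Et2O, −78 °C, 15 min; 24, −78 → −40 °C; aq. NH4Cl
Reagents that add atoms: none
Why: Bromine–lithium exchange at −78 °C is faster than any deprotonation or O-to-C silyl shift, and 25 adds to the aldehyde to give the carbinol as an inconsequential pair of epimers. This inverts the polarity of a Friedel–Crafts acylation, whose Lewis acid would ionise the C7 benzylic ether and the C2–O1 bond.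

Step 13
Reactants: 26 1-[(2R)-7-(methoxymethyl)-2-(prop-1-en-2-yl)-6-(triisopropylsilyloxy)-4-[2-(trimethylsilyl)ethoxy]-2,3-dihydro-1-benzofuran-5-yl]-2-methylpropan-1-ol
Product: 27 1-[(2R)-7-(methoxymethyl)-2-(prop-1-en-2-yl)-6-(triisopropylsilyloxy)-4-[2-(trimethylsilyl)ethoxy]-2,3-dihydro-1-benzofuran-5-yl]-2-methylpropan-1-one
Conditions: Dess–Martin periodinane, NaHCO3, CH2Cl2, 0 → 20 °C
Reagents that add atoms: none
Why: Dess–Martin oxidation of the benzylic secondary alcohol under buffered, non-acidic conditions; the isopropenyl group, the silicon-based ethers and the benzylic ether are inert.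

Step 14
Reactants: 28 ethyl 3-oxopentanoate; 29 N-methoxy-N-methylpropanamide
Product: 31 ethyl 4-methyl-3,5-dioxoheptanoate, via ester dianion 30 (not isolated)
Conditions: NaH, THF, 0 °C; n-BuLi, −10 °C; 29, 0 → 20 °C; aq. HCl
Reagents that add atoms: none
Why: The dianion of the β-keto ester reacts at its more basic γ-carbon, and the N-methoxy-N-methylamide gives a chelated adduct that collapses to the 3,5-diketo ester only on work-up, which prevents over-addition.

Step 15
Reactants: 31 ethyl 4-methyl-3,5-dioxoheptanoate
Product: 32 6-ethyl-4-hydroxy-5-methyl-2H-pyran-2-one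
Conditions: 1,8-diazabicyclo[5.4.0]undec-7-ene (1.2 equiv), PhMe, reflux; aq. HCl
Reagents that add atoms: none
Why: Base-induced lactonisation: the enol oxygen of the C5 ketone attacks the ester with loss of ethanol and the ring tautomerises to the 4-hydroxy-2-pyranone, the standard closure of 3,5-dioxo esters.

Step 16
Reactants: 27 1-[(2R)-7-(methoxymethyl)-2-(prop-1-en-2-yl)-6-(triisopropylsilyloxy)-4-[2-(trimethylsilyl)ethoxy]-2,3-dihydro-1-benzofuran-5-yl]-2-methylpropan-1-one; 32 6-ethyl-4-hydroxy-5-methyl-2H-pyran-2-one
Product: 35 6-ethyl-4-hydroxy-3-{[(2R)-4,6-dihydroxy-5-(2-methylpropanoyl)-2-(prop-1-en-2-yl)-2,3-dihydro-1-benzofuran-7-yl]methyl}-5-methyl-2H-pyran-2-one, via diphenol 33 (not isolated), via quinone methide 34 (not isolated)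
Conditions: Bu4NF (5 equiv), 32 (1.5 equiv), THF–HCONMe2, 0 → 60 °C, Ar; cold dilute HCl to pH 4
Reagents that add atoms: none
Why: Fluoride cleaves the aryl silyl ether at O6 and fragments the 2-(trimethylsilyl)ethyl ether at O4 (ethene and Me3SiF), both helped by the ortho acyl group, and the phenoxide of 33 expels methoxide from the C7 benzylic carbon to give o-quinone methide 34. The pyranone anion adds through C3 to the exocyclic methylene, driven by re-aromatisation; O-alkylation is reversible through 34, so the C-linked product should accumulate. C2 is not involved and no acid is used before work-up.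

## Compound list

1 | 2-(trimethylsilyl)ethanol | C[Si](C)(C)CCO | starting material
2 | trichloroethene | ClC=C(Cl)Cl | starting material
3 | {2-[(E)-1,2-dichloroethenoxy]ethyl}trimethylsilane | C[Si](C)(C)CCO/C(Cl)=C\Cl | intermediate
4 | lithium 2-[2-(trimethylsilyl)ethoxy]ethynide | [Li]C#COCC[Si](C)(C)C | intermediate
5 | [2-(ethynyloxy)ethyl]trimethylsilane | C#COCC[Si](C)(C)C | intermediate
6 | 5-methylhex-4-enoic acid | CC(C)=CCCC(=O)O | starting material
7 | 5-methylhex-4-enoyl chloride | CC(C)=CCCC(=O)Cl | intermediate
8 | 5-methylhexa-1,4-dien-1-one (prenylketene) | CC(C)=CCC=C=O | intermediate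
9 | 4-(3-methylbut-2-en-1-yl)-3-[2-(trimethylsilyl)ethoxy]cyclobut-2-en-1-one (racemic) | C[Si](C)(C)CCOC1=CC(=O)C1CC=C(C)C | intermediate
10 | 3-methoxyprop-1-yne | COCC#C | starting material
11 | lithium 3-methoxyprop-1-yn-1-ide | COCC#C[Li] | intermediate
12 | lithium 3-methoxyprop-1-yn-1-olate | COCC#CO[Li] | intermediate
13 | 3-methoxy-1-(triisopropylsilyloxy)prop-1-yne | COCC#CO[Si](C(C)C)(C(C)C)C(C)C | intermediate
14 | 7-methyl-3-[2-(trimethylsilyl)ethoxy]octa-1,3,6-trien-1-one | CC(C)=CCC=C(C=C=O)OCC[Si](C)(C)C | intermediate
15 | 2-(methoxymethyl)-4-{5-methyl-1-[2-(trimethylsilyl)ethoxy]hexa-1,4-dien-1-yl}-3-(triisopropylsilyloxy)cyclobut-2-en-1-one | COCC1=C(O[Si](C(C)C)(C(C)C)C(C)C)C(C(OCC[Si](C)(C)C)=CCC=C(C)C)C1=O | intermediate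
16 | 2-(methoxymethyl)-9-methyl-3-(triisopropylsilyloxy)-5-[2-(trimethylsilyl)ethoxy]deca-1,3,5,8-tetraen-1-one | COCC(=C=O)C(O[Si](C(C)C)(C(C)C)C(C)C)=CC(OCC[Si](C)(C)C)=CCC=C(C)C | intermediate
17 | 6-(methoxymethyl)-2-(3-methylbut-2-en-1-yl)-5-(triisopropylsilyloxy)-3-[2-(trimethylsilyl)ethoxy]phenol | COCc1c(O)c(CC=C(C)C)c(OCC[Si](C)(C)C)cc1O[Si](C(C)C)(C(C)C)C(C)C | intermediate
18 | 6-(methoxymethyl)-2-(3-methylbut-2-en-1-yl)-5-(triisopropylsilyloxy)-3-[2-(trimethylsilyl)ethoxy]phenyl acetate | COCc1c(OC(C)=O)c(CC=C(C)C)c(OCC[Si](C)(C)C)cc1O[Si](C(C)C)(C(C)C)C(C)C | intermediate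
19 | 2-{[(2S)-3,3-dimethyloxiran-2-yl]methyl}-6-(methoxymethyl)-5-(triisopropylsilyloxy)-3-[2-(trimethylsilyl)ethoxy]phenyl acetate | COCc1c(OC(C)=O)c(C[C@@H]2OC2(C)C)c(OCC[Si](C)(C)C)cc1O[Si](C(C)C)(C(C)C)C(C)C | intermediate
20 | 2-{[(2S)-3,3-dimethyloxiran-2-yl]methyl}-6-(methoxymethyl)-5-(triisopropylsilyloxy)-3-[2-(trimethylsilyl)ethoxy]phenol | COCc1c(O)c(C[C@@H]2OC2(C)C)c(OCC[Si](C)(C)C)cc1O[Si](C(C)C)(C(C)C)C(C)C | intermediate
21 | 2-[(2R)-7-(methoxymethyl)-6-(triisopropylsilyloxy)-4-[2-(trimethylsilyl)ethoxy]-2,3-dihydro-1-benzofuran-2-yl]propan-2-ol | CC(C)(O)[C@H]1Cc2c(OCC[Si](C)(C)C)cc(O[Si](C(C)C)(C(C)C)C(C)C)c(COC)c2O1 | intermediate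
22 | 2-[(2R)-5-bromo-7-(methoxymethyl)-6-(triisopropylsilyloxy)-4-[2-(trimethylsilyl)ethoxy]-2,3-dihydro-1-benzofuran-2-yl]propan-2-ol | CC(C)(O)[C@H]1Cc2c(OCC[Si](C)(C)C)c(Br)c(O[Si](C(C)C)(C(C)C)C(C)C)c(COC)c2O1 | intermediate
23 | (2R)-5-bromo-7-(methoxymethyl)-2-(prop-1-en-2-yl)-6-(triisopropylsilyloxy)-4-[2-(trimethylsilyl)ethoxy]-2,3-dihydro-1-benzofuran | C=C(C)[C@H]1Cc2c(OCC[Si](C)(C)C)c(Br)c(O[Si](C(C)C)(C(C)C)C(C)C)c(COC)c2O1 | intermediate
24 | 2-methylpropanal | CC(C)C=O | starting material
25 | (2R)-5-lithio-7-(methoxymethyl)-2-(prop-1-en-2-yl)-6-(triisopropylsilyloxy)-4-[2-(trimethylsilyl)ethoxy]-2,3-dihydro-1-benzofuran | C=C(C)[C@H]1Cc2c(OCC[Si](C)(C)C)c([Li])c(O[Si](C(C)C)(C(C)C)C(C)C)c(COC)c2O1 | intermediate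
26 | 1-[(2R)-7-(methoxymethyl)-2-(prop-1-en-2-yl)-6-(triisopropylsilyloxy)-4-[2-(trimethylsilyl)ethoxy]-2,3-dihydro-1-benzofuran-5-yl]-2-methylpropan-1-ol (both carbinol epimers) | C=C(C)[C@H]1Cc2c(OCC[Si](C)(C)C)c(C(O)C(C)C)c(O[Si](C(C)C)(C(C)C)C(C)C)c(COC)c2O1 | intermediate
27 | 1-[(2R)-7-(methoxymethyl)-2-(prop-1-en-2-yl)-6-(triisopropylsilyloxy)-4-[2-(trimethylsilyl)ethoxy]-2,3-dihydro-1-benzofuran-5-yl]-2-methylpropan-1-one | C=C(C)[C@H]1Cc2c(OCC[Si](C)(C)C)c(C(=O)C(C)C)c(O[Si](C(C)C)(C(C)C)C(C)C)c(COC)c2O1 | intermediate
28 | ethyl 3-oxopentanoate | CCC(=O)CC(=O)OCC | starting material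
29 | N-methoxy-N-methylpropanamide | CCC(=O)N(C)OC | starting material
30 | sodium lithium dianion of ethyl 3-oxopentanoate (bis-enolate) | CCOC([O-])=CC([O-])=CC.[Na+].[Li+] | intermediate
31 | ethyl 4-methyl-3,5-dioxoheptanoate (racemic, enolisable) | CCOC(=O)CC(=O)C(C)C(=O)CC | intermediate
32 | 6-ethyl-4-hydroxy-5-methyl-2H-pyran-2-one | CCc1oc(=O)cc(O)c1C | intermediate
33 | 1-[(2R)-4,6-dihydroxy-7-(methoxymethyl)-2-(prop-1-en-2-yl)-2,3-dihydro-1-benzofuran-5-yl]-2-methylpropan-1-one | C=C(C)[C@H]1Cc2c(O)c(C(=O)C(C)C)c(O)c(COC)c2O1 | intermediate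
34 | (2R)-4-hydroxy-7-methylidene-5-(2-methylpropanoyl)-2-(prop-1-en-2-yl)-2,3-dihydro-1-benzofuran-6(7H)-one | C=C(C)[C@H]1CC2=C(O1)C(=C)C(=O)C(C(=O)C(C)C)=C2O | intermediate
35 | 6-ethyl-4-hydroxy-3-{[(2R)-4,6-dihydroxy-5-(2-methylpropanoyl)-2-(prop-1-en-2-yl)-2,3-dihydro-1-benzofuran-7-yl]methyl}-5-methyl-2H-pyran-2-one | C=C(C)[C@H]1Cc2c(O)c(C(=O)C(C)C)c(O)c(Cc3c(O)c(C)c(CC)oc3=O)c2O1 | target

## Step count and least certain steps

Total: 16 steps. Longest linear sequence: 12 steps (1, 2, 4, 6, 7, 8, 9, 10, 11, 12, 13, 16).

**Step 6 (key step).**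
- Risk: the vinylogous-ester cyclobutenone 9 may open only at a temperature at which 13 rearranges by 1,3-silyl shift to a silylketene, or at which vinylketene 14 is lost to dimerisation and to acylation of the product phenol. The propargylic ether also lowers the nucleophilicity of 13.
- Fallback: generate 14 at room temperature from an acyclic precursor instead of from 9. It sets out from alcohol 1 and siloxyalkyne 13 and returns at 17. Commercial ethyl 7-methyl-3-oxooct-6-enoate F1 is O-alkylated with 1 under Mitsunobu conditions (PPh3, diisopropyl azodicarboxylate, THF) to ethyl (2E)-7-methyl-3-[2-(trimethylsilyl)ethoxy]octa-2,6-dienoate F2. Saponification (LiOH, THF–H2O) gives (2E)-7-methyl-3-[2-(trimethylsilyl)ethoxy]octa-2,6-dienoic acid F3, and 1-chloro-N,N,2-trimethylprop-1-en-1-amine converts it under neutral conditions into (2E)-7-methyl-3-[2-(trimethylsilyl)ethoxy]octa-2,6-dienoyl chloride F4. Slow addition of F4 to Et3N and 13 in toluene at 20 °C should give 14 by 1,4-dehydrochlorination, as isopropenylketene forms from 3-methylbut-2-enoyl chloride; warming to 80 °C completes the cascade through 15 and 16 to 17.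

**Step 8.**
- Risk: oxidation of the very electron-rich arene by the dioxirane or by KHSO5, above all after premature loss of the acetate, and incomplete facial selectivity.
- Fallback: a Tsuji–Trost allylic etherification that needs no arene-compatible epoxidation. It sets out from 18 and returns at 23, replacing steps 8 to 11, so the regiochemical question of the dehydration in step 11 (methyl versus ring hydrogen) disappears as well. Allylic oxidation of 18 (SeO2 cat., t-BuOOH, CH2Cl2) gives 2-[(2E)-4-hydroxy-3-methylbut-2-en-1-yl]-6-(methoxymethyl)-5-(triisopropylsilyloxy)-3-[2-(trimethylsilyl)ethoxy]phenyl acetate F5. Methyl chloroformate and pyridine give 2-{(2E)-4-[(methoxycarbonyl)oxy]-3-methylbut-2-en-1-yl}-6-(methoxymethyl)-5-(triisopropylsilyloxy)-3-[2-(trimethylsilyl)ethoxy]phenyl acetate F6. Hydrazine at 0 °C removes only the aryl acetate to give (2E)-4-{2-hydroxy-3-(methoxymethyl)-4-(triisopropylsilyloxy)-6-[2-(trimethylsilyl)ethoxy]phenyl}-2-methylbut-2-en-1-yl methyl carbonate F7. Zerovalent palladium (Pd2(dba)3·CHCl3) with one enantiomer of N,N′-bis[2-(diphenylphosphino)benzoyl]cyclohexane-1,2-diamine, chosen on a model phenol so that the (2R) ring forms, ionises the carbonate, and the phenol closes the five-membered ring at the internal allyl terminus to give (2R)-7-(methoxymethyl)-2-(prop-1-en-2-yl)-6-(triisopropylsilyloxy)-4-[2-(trimethylsilyl)ethoxy]-2,3-dihydro-1-benzofuran F8. N-Bromosuccinimide at −78 °C, where the trioxygenated arene should outpace the alkene, gives 23.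

**Step 12.**
- Risk: in the aryllithium flanked by two oxygens, silyl migration from O6 to C5 may set in, or proton transfer from the enolisable aldehyde may replace addition at the crowded carbon.
- Fallback: reverse the roles of the two carbons. It sets out from 23 (through 25) and returns at 26. 25 is quenched at −78 °C with HCONMe2, a small and non-enolisable electrophile, to give (2R)-7-(methoxymethyl)-2-(prop-1-en-2-yl)-6-(triisopropylsilyloxy)-4-[2-(trimethylsilyl)ethoxy]-2,3-dihydro-1-benzofuran-5-carbaldehyde F9. Addition of i-PrMgCl in the presence of LaCl3·2LiCl, which suppresses β-hydride reduction, gives 26.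

**Step 16.**
- Risk: expulsion of methoxide from the acyl-stabilised phenoxide may be slow, so that 34 forms in low concentration and is intercepted by fluoride or hydroxide, or the silylethyl ether may fragment only sluggishly.
- Fallback: form the bridge by reductive alkylation instead of quinone methide capture. It sets out from 27 and returns at 35. 2,3-Dichloro-5,6-dicyano-1,4-benzoquinone in wet CH2Cl2 oxidises the electron-rich benzylic methyl ether to (2R)-5-(2-methylpropanoyl)-2-(prop-1-en-2-yl)-6-(triisopropylsilyloxy)-4-[2-(trimethylsilyl)ethoxy]-2,3-dihydro-1-benzofuran-7-carbaldehyde F10. Bu4NF removes both silicon-based groups to give (2R)-4,6-dihydroxy-5-(2-methylpropanoyl)-2-(prop-1-en-2-yl)-2,3-dihydro-1-benzofuran-7-carbaldehyde F11. With 32, L-proline (cat.) and diethyl 2,6-dimethyl-1,4-dihydropyridine-3,5-dicarboxylate, Knoevenagel condensation gives 3-{[(2R)-4,6-dihydroxy-5-(2-methylpropanoyl)-2-(prop-1-en-2-yl)-2,3-dihydro-1-benzofuran-7-yl]methylidene}-6-ethyl-5-methyl-2H-pyran-2,4(3H)-dione F12, which is reduced in the flask by hydride transfer to 35.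

## Further compounds

F1 | step 6 | ethyl 7-methyl-3-oxooct-6-enoate | CCOC(=O)CC(=O)CCC=C(C)C
F2 | step 6 | ethyl (2E)-7-methyl-3-[2-(trimethylsilyl)ethoxy]octa-2,6-dienoate | CCOC(=O)/C=C(/OCC[Si](C)(C)C)CCC=C(C)C
F3 | step 6 | (2E)-7-methyl-3-[2-(trimethylsilyl)ethoxy]octa-2,6-dienoic acid | OC(=O)/C=C(/OCC[Si](C)(C)C)CCC=C(C)C
F4 | step 6 | (2E)-7-methyl-3-[2-(trimethylsilyl)ethoxy]octa-2,6-dienoyl chloride | ClC(=O)/C=C(/OCC[Si](C)(C)C)CCC=C(C)C
F5 | step 8 | 2-[(2E)-4-hydroxy-3-methylbut-2-en-1-yl]-6-(methoxymethyl)-5-(triisopropylsilyloxy)-3-[2-(trimethylsilyl)ethoxy]phenyl acetate | COCc1c(OC(C)=O)c(C/C=C(\C)CO)c(OCC[Si](C)(C)C)cc1O[Si](C(C)C)(C(C)C)C(C)C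
F6 | step 8 | 2-{(2E)-4-[(methoxycarbonyl)oxy]-3-methylbut-2-en-1-yl}-6-(methoxymethyl)-5-(triisopropylsilyloxy)-3-[2-(trimethylsilyl)ethoxy]phenyl acetate | COCc1c(OC(C)=O)c(C/C=C(\C)COC(=O)OC)c(OCC[Si](C)(C)C)cc1O[Si](C(C)C)(C(C)C)C(C)C
F7 | step 8 | (2E)-4-{2-hydroxy-3-(methoxymethyl)-4-(triisopropylsilyloxy)-6-[2-(trimethylsilyl)ethoxy]phenyl}-2-methylbut-2-en-1-yl methyl carbonate | COCc1c(O)c(C/C=C(\C)COC(=O)OC)c(OCC[Si](C)(C)C)cc1O[Si](C(C)C)(C(C)C)C(C)C
F8 | step 8 | (2R)-7-(methoxymethyl)-2-(prop-1-en-2-yl)-6-(triisopropylsilyloxy)-4-[2-(trimethylsilyl)ethoxy]-2,3-dihydro-1-benzofuran | C=C(C)[C@H]1Cc2c(OCC[Si](C)(C)C)cc(O[Si](C(C)C)(C(C)C)C(C)C)c(COC)c2O1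
F9 | step 12 | (2R)-7-(methoxymethyl)-2-(prop-1-en-2-yl)-6-(triisopropylsilyloxy)-4-[2-(trimethylsilyl)ethoxy]-2,3-dihydro-1-benzofuran-5-carbaldehyde | C=C(C)[C@H]1Cc2c(OCC[Si](C)(C)C)c(C=O)c(O[Si](C(C)C)(C(C)C)C(C)C)c(COC)c2O1
F10 | step 16 | (2R)-5-(2-methylpropanoyl)-2-(prop-1-en-2-yl)-6-(triisopropylsilyloxy)-4-[2-(trimethylsilyl)ethoxy]-2,3-dihydro-1-benzofuran-7-carbaldehyde | C=C(C)[C@H]1Cc2c(OCC[Si](C)(C)C)c(C(=O)C(C)C)c(O[Si](C(C)C)(C(C)C)C(C)C)c(C=O)c2O1
F11 | step 16 | (2R)-4,6-dihydroxy-5-(2-methylpropanoyl)-2-(prop-1-en-2-yl)-2,3-dihydro-1-benzofuran-7-carbaldehyde | C=C(C)[C@H]1Cc2c(O)c(C(=O)C(C)C)c(O)c(C=O)c2O1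
F12 | step 16 | 3-{[(2R)-4,6-dihydroxy-5-(2-methylpropanoyl)-2-(prop-1-en-2-yl)-2,3-dihydro-1-benzofuran-7-yl]methylidene}-6-ethyl-5-methyl-2H-pyran-2,4(3H)-dione | C=C(C)[C@H]1Cc2c(O)c(C(=O)C(C)C)c(O)c(C=C3C(=O)OC(CC)=C(C)C3=O)c2O1
A1 | alternative 1 | 4-O-tert-butyldimethylsilyl ether of 35 | C=C(C)[C@H]1Cc2c(O[Si](C)(C)C(C)(C)C)c(C(=O)C(C)C)c(O)c(Cc3c(O)c(C)c(CC)oc3=O)c2O1
A2 | alternative 1 | tricyclic lactone acid chloride: (2R)-2-isopropenyl-5-(2-methylpropanoyl)-4-(tert-butyldimethylsilyloxy)-2,3-dihydrobenzofuran with O6 and the C7 methylene tied into a 3-(chlorocarbonyl)dihydrocoumarin ring | C=C(C)[C@H]1Cc2c(O[Si](C)(C)C(C)(C)C)c(C(=O)C(C)C)c3OC(=O)C(C(Cl)=O)Cc3c2O1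
A3 | alternative 1 | 3-(trimethylsilyloxy)pent-2-ene | CC=C(CC)O[Si](C)(C)C
A4 | alternative 2 | (2R)-7-(tert-butyldimethylsilyloxymethyl)-4,6-bis(methoxymethoxy)-2-[2-(triethylsilyloxy)propan-2-yl]-2,3-dihydrobenzofuran | CC(C)(O[Si](CC)(CC)CC)[C@H]1Cc2c(OCOC)cc(OCOC)c(CO[Si](C)(C)C(C)(C)C)c2O1
A5 | alternative 2 | tert-butyl{[2-iodo-4,6-bis(methoxymethoxy)phenyl]methoxy}dimethylsilane | COCOc1cc(I)c(CO[Si](C)(C)C(C)(C)C)c(OCOC)c1
A6 | alternative 2 | (2R)-2-[2-(triethylsilyloxy)propan-2-yl]oxirane | CC(C)(O[Si](CC)(CC)CC)[C@H]1CO1
A7 | alternative 3 | 1-[(2R)-4,6-dihydroxy-2-(prop-1-en-2-yl)-2,3-dihydrobenzofuran-5-yl]-2-methylpropan-1-one | C=C(C)[C@H]1Cc2c(O)c(C(=O)C(C)C)c(O)cc2O1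
A8 | alternative 3 | methyl (5R)-2-(5-methyl-2,4-dioxohexyl)-5-(prop-1-en-2-yl)-4,5-dihydrofuran-3-carboxylate | C=C(C)[C@H]1CC(C(=O)OC)=C(CC(=O)CC(=O)C(C)C)O1
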